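**Assumptions.** The target has no stereocentre and no stereogenic double bond (both chromene alkenes are cis by ring constraint), so it is achiral and is made as the single compound drawn. Small reagents that end up as skeletal carbon (prenyl bromide, acetyl chloride, DMF dimethyl acetal, prenal, 3-chloro-3-methylbut-1-yne) are numbered as starting materials; MOMCl, MeI and Ac2O are protecting-group reagents.

## Retrosynthetic overview

1. Target 29 ⇐ isoflavone quinone 27: the furan ring (C2–O2′) is closed last by a redox-neutral cycloisomerisation in which the quinone is the internal oxidant, then the 5-acetate is removed.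
2. 27 ⇐ pyranochromone acetate 17 + chromenequinone 26: the C3–C1′ bond is made by Pd(II)-catalysed dehydrogenative C3–H/C6–H coupling.
3. 17 ⇐ 5,7-dihydroxy-6-prenylchromone 14 (pyran annulated at the only free carbon, C8) ⇐ acetophenone 10 (γ-pyrone closed through the only free OH) ⇐ symmetric phenol 7 ⇐ resorcinol (ortho-lithiation/prenylation, then Ir-catalysed meta C–H borylation/oxidation).
4. 26 ⇐ 5,8-dimethoxy-2,2-dimethylchromene 25 (propargyl ether Claisen) ⇐ 2,5-dimethoxyphenol ⇐ hydroquinone.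
5. Ring order: ring A (given) → γ-pyrone → ring-A pyran; ring B (given) → ring-B pyran → quinone; union; furan last.

## Route

Step 1
Reactants: 1 resorcinol
Product: 2 1,3-bis(methoxymethoxy)benzene
Conditions: NaH (2.4 equiv), DMF, 0 °C; MOMCl (2.4 equiv), 0 °C to rt
Reagents that add atoms: chloromethyl methyl ether, COCCl
Why: Williamson O-alkylation of the bis-phenoxide installs two MOM acetals that protect the phenols and direct the lithiation in step 2.

Step 2
Reactants: 2 1,3-bis(methoxymethoxy)benzene; 3 prenyl bromide (1-bromo-3-methylbut-2-ene)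
Product: 5 1,3-bis(methoxymethoxy)-2-(3-methylbut-2-en-1-yl)benzene, via aryllithium 4 (not isolated)
Conditions: n-BuLi (1.1 equiv), THF, 0 °C, 1 h; CuBr·SMe2 (10 mol %), 3 (1.2 equiv), −78 °C to rt
Reagents that add atoms: prenyl bromide (3), CC(C)=CCBr; n-butyllithium, [Li]CCCC (lithium of 4 only)
Why: Directed ortho-metalation removes the C2–H flanked by both OMOM groups, and the aryllithium is allylated at the primary carbon of prenyl bromide (copper-catalysed SN2), which fixes the prenyl group between the two future ring-A oxygens O5 and O7.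

Step 3
Reactants: 5 1,3-bis(methoxymethoxy)-2-(3-methylbut-2-en-1-yl)benzene
Product: 7 3,5-bis(methoxymethoxy)-4-(3-methylbut-2-en-1-yl)phenol, via pinacol boronate 6 (not isolated)
Conditions: [Ir(OMe)(cod)]2 (1.5 mol %), dtbpy (3 mol %), B2pin2 (0.6 equiv), THF, 60 °C; then NaOH (aq), 30 % H2O2, 0 °C
Reagents that add atoms: hydrogen peroxide, OO; bis(pinacolato)diboron, CC1(C)OB(OC1(C)C)B1OC(C)(C)C(C)(C)O1 (boron of 6 only)
Why: Sterically controlled Ir-catalysed C–H borylation occurs at the only arene C–H with no ortho substituent (para to prenyl; the trisubstituted alkene is inert), and alkaline peroxide oxidation of the C–B bond gives a C2-symmetric phenol whose OH becomes the pyrone oxygen.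

Step 4
Reactants: 7 3,5-bis(methoxymethoxy)-4-(3-methylbut-2-en-1-yl)phenol; 8 acetyl chloride
Product: 10 1-[6-hydroxy-2,4-bis(methoxymethoxy)-3-(3-methylbut-2-en-1-yl)phenyl]ethan-1-one, via bromomagnesium phenoxide 9 (not isolated)
Conditions: EtMgBr (1.05 equiv), Et2O, 0 °C; solvent switch to toluene; AcCl (1.1 equiv), rt
Reagents that add atoms: acetyl chloride (8), CC(Cl)=O; ethylmagnesium bromide, CC[Mg]Br (MgBr of 9 only)
Why: Magnesium-templated ortho-C-acylation of a bromomagnesium phenoxide (a non-acidic Friedel–Crafts variant) is unambiguous here because the para position is blocked and the two ortho positions are equivalent, and it spares the MOM acetals and the prenyl group.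

Step 5
Reactants: 10 1-[6-hydroxy-2,4-bis(methoxymethoxy)-3-(3-methylbut-2-en-1-yl)phenyl]ethan-1-one; 11 N,N-dimethylformamide dimethyl acetal
Product: 14 5,7-dihydroxy-6-(3-methylbut-2-en-1-yl)-4H-chromen-4-one, via enaminone 12 (not isolated), via bis-MOM chromone 13 (not isolated)
Conditions: 11 (3 equiv), toluene, 100 °C, evaporate; 3 M HCl/MeOH, 0 °C to rt, 30 min; then 45 °C, 2 h
Reagents that add atoms: N,N-dimethylformamide dimethyl acetal (11), COC(OC)N(C)C
Why: Enaminone condensation followed by fast acid-induced addition–elimination through the only free hydroxyl closes the γ-pyrone before the acetals are cleaved, so the prenyl group ends at C6 and not C8; the slower acetal methanolysis then frees 5-OH and 7-OH.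

Step 6
Reactants: 14 5,7-dihydroxy-6-(3-methylbut-2-en-1-yl)-4H-chromen-4-one; 15 3-methylbut-2-enal (prenal)
Product: 16 5-hydroxy-8,8-dimethyl-6-(3-methylbut-2-en-1-yl)-4H,8H-pyrano[2,3-h]chromen-4-one
Conditions: 15 (3 equiv), pyridine, 120 °C (sealed tube)
Reagents that add atoms: 3-methylbut-2-enal (15), CC(C)=CC=O
Why: Aldol-type C-alkylation at C8 (the only unsubstituted nucleophilic ring carbon), dehydration to an o-quinone methide and oxa-6π electrocyclisation through the non-chelated 7-OH give the angular 2,2-dimethylpyran as the only possible regioisomer.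

Step 7
Reactants: 16 5-hydroxy-8,8-dimethyl-6-(3-methylbut-2-en-1-yl)-4H,8H-pyrano[2,3-h]chromen-4-one
Product: 17 8,8-dimethyl-6-(3-methylbut-2-en-1-yl)-4-oxo-4H,8H-pyrano[2,3-h]chromen-5-yl acetate
Conditions: Ac2O (3 equiv), DMAP (0.2 equiv), pyridine, CH2Cl2, rt
Reagents that add atoms: acetic anhydride, CC(=O)OC(C)=O
Why: DMAP-catalysed acylation masks the chelated 5-OH so that it cannot undergo Pd(II)-mediated Wacker-type cyclisation onto the neighbouring prenyl group in step 13.

Step 8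
Reactants: 18 hydroquinone
Product: 19 1,4-dimethoxybenzene
Conditions: MeI (2.5 equiv), K2CO3, acetone, reflux
Reagents that add atoms: iodomethane, CI
Why: Williamson methylation gives the bis-ether that serves both as ortho-directing group and as latent quinone.

Step 9
Reactants: 19 1,4-dimethoxybenzene
Product: 22 2,5-dimethoxyphenol, via aryllithium 20 (not isolated), via dimethyl boronate 21 (not isolated)
Conditions: n-BuLi (1.2 equiv), TMEDA, Et2O, 0 °C to rt; B(OMe)3, −78 °C to rt; AcOH, 30 % H2O2, 0 °C to rt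
Reagents that add atoms: hydrogen peroxide, OO; n-butyllithium, [Li]CCCC (lithium of 20 only); trimethyl borate, COB(OC)OC (boron and methoxy groups of 21 only)
Why: Directed ortho-metalation next to a methoxy group (all four ring C–H are equivalent), borate trapping and peroxide oxidation introduce the third oxygen of ring B.

Step 10
Reactants: 22 2,5-dimethoxyphenol; 23 3-chloro-3-methylbut-1-yne
Product: 24 1,4-dimethoxy-2-[(2-methylbut-3-yn-2-yl)oxy]benzene
Conditions: 23 (2 equiv), K2CO3, KI (cat.), CuI (cat.), acetone, reflux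
Reagents that add atoms: 3-chloro-3-methylbut-1-yne (23), CC(C)(Cl)C#C
Why: Copper-assisted propargylic substitution of the tertiary chloride by the phenoxide gives the aryl 1,1-dimethylpropargyl ether.

Step 11
Reactants: 24 1,4-dimethoxy-2-[(2-methylbut-3-yn-2-yl)oxy]benzene
Product: 25 5,8-dimethoxy-2,2-dimethyl-2H-chromene
Conditions: N,N-diethylaniline, 190 °C
Reagents that add atoms: none
Why: Aromatic propargyl Claisen rearrangement to the only free ortho carbon, then [1,5]-H shift and oxa-6π electrocyclisation, gives the chromene with the methoxy groups at C5 and C8.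

Step 12
Reactants: 25 5,8-dimethoxy-2,2-dimethyl-2H-chromene
Product: 26 2,2-dimethyl-2H-chromene-5,8-dione
Conditions: CAN (2.5 equiv), MeCN/H2O 2:1, 0 °C, 15 min
Reagents that add atoms: water, O
Why: Ceric ammonium nitrate oxidative demethylation of the para-dimethoxyarene gives the chromenequinone; the chromene alkene is not touched at 0 °C.

Step 13
Reactants: 17 8,8-dimethyl-6-(3-methylbut-2-en-1-yl)-4-oxo-4H,8H-pyrano[2,3-h]chromen-5-yl acetate; 26 2,2-dimethyl-2H-chromene-5,8-dione
Product: 27 3-(2,2-dimethyl-5,8-dioxo-5,8-dihydro-2H-chromen-6-yl)-8,8-dimethyl-6-(3-methylbut-2-en-1-yl)-4-oxo-4H,8H-pyrano[2,3-h]chromen-5-yl acetate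
Conditions: Pd(OAc)2 (10 mol %), Ag2CO3 (1.5 equiv), 26 (2 equiv), PivOH (5 equiv), 1,4-dioxane, 90 °C
Reagents that add atoms: none
Why: Pd(II)-catalysed dehydrogenative (oxidative Heck-type) coupling of a chromone with a quinone: electrophilic palladation at the enol-ether carbon C3 (ring A has no aryl C–H), insertion into the quinone C6=C7 bond with the chromonyl group going to C6 (β to C8=O, the carbonyl that is not deactivated as a vinylogous ester by the pyran oxygen), β-hydride elimination, and silver reoxidation of Pd(0).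

Step 14
Reactants: 27 3-(2,2-dimethyl-5,8-dioxo-5,8-dihydro-2H-chromen-6-yl)-8,8-dimethyl-6-(3-methylbut-2-en-1-yl)-4-oxo-4H,8H-pyrano[2,3-h]chromen-5-yl acetate
Product: 29 CNP0323631.0 (target), via acetylated coumaronochromone 28 (not isolated)
Conditions: Sc(OTf)3 (10 mol %), MeCN, 40 °C, Ar; then MeOH, K2CO3 (0.2 equiv), 0 °C, Ar
Reagents that add atoms: none
Why: Proposed new method: Lewis-acid-catalysed redox-neutral cycloisomerisation of a 3-quinonylchromone to a 5′-hydroxycoumaronochromone. Sc(III) on the C4 carbonyl gives C2 oxocarbenium (4-oxidobenzopyrylium) character; the quinone C5=O oxygen, the more basic vinylogous-ester carbonyl and the only oxygen that can reach C2 through a five-membered transition state, adds to C2 to give a dienolate/alkoxy-stabilised oxocarbenium zwitterion; transfer of the C2 proton to the C8 oxygen then restores the chromone C2=C3 bond and aromatises ring B, so the quinone acts as internal oxidant and C8=O becomes the 5′-OH. Attack of the chromone carbonyl on quinone C7 can only give a reversible pyrylium adduct. The closest known reactions are the final O-cyclisation of the Nenitzescu benzofuran synthesis and the acid- or light-induced cyclisation of 2-arylbenzoquinones to dibenzofuran-2-ols; the second stage is an ordinary carbonate-catalysed methanolysis of the aryl acetate.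

## Compound list

1 | resorcinol | Oc1cccc(O)c1 | starting material
2 | 1,3-bis(methoxymethoxy)benzene | COCOc1cccc(OCOC)c1 | intermediate
3 | prenyl bromide (1-bromo-3-methylbut-2-ene) | CC(C)=CCBr | starting material
4 | [2,6-bis(methoxymethoxy)phenyl]lithium | [Li]c1c(OCOC)cccc1OCOC | intermediate
5 | 1,3-bis(methoxymethoxy)-2-(3-methylbut-2-en-1-yl)benzene | COCOc1cccc(OCOC)c1CC=C(C)C | intermediate
6 | 2-[3,5-bis(methoxymethoxy)-4-(3-methylbut-2-en-1-yl)phenyl]-4,4,5,5-tetramethyl-1,3,2-dioxaborolane | COCOc1cc(B2OC(C)(C)C(C)(C)O2)cc(OCOC)c1CC=C(C)C | intermediate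
7 | 3,5-bis(methoxymethoxy)-4-(3-methylbut-2-en-1-yl)phenol | COCOc1cc(O)cc(OCOC)c1CC=C(C)C | intermediate
8 | acetyl chloride | CC(Cl)=O | starting material
9 | bromomagnesium 3,5-bis(methoxymethoxy)-4-(3-methylbut-2-en-1-yl)phenoxide | Br[Mg]Oc1cc(OCOC)c(CC=C(C)C)c(OCOC)c1 | intermediate
10 | 1-[6-hydroxy-2,4-bis(methoxymethoxy)-3-(3-methylbut-2-en-1-yl)phenyl]ethan-1-one | CC(=O)c1c(O)cc(OCOC)c(CC=C(C)C)c1OCOC | intermediate
11 | N,N-dimethylformamide dimethyl acetal | COC(OC)N(C)C | starting material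
12 | (E)-3-(dimethylamino)-1-[6-hydroxy-2,4-bis(methoxymethoxy)-3-(3-methylbut-2-en-1-yl)phenyl]prop-2-en-1-one | CN(C)/C=C/C(=O)c1c(O)cc(OCOC)c(CC=C(C)C)c1OCOC | intermediate
13 | 5,7-bis(methoxymethoxy)-6-(3-methylbut-2-en-1-yl)-4H-chromen-4-one | O=c1ccoc2cc(OCOC)c(CC=C(C)C)c(OCOC)c12 | intermediate
14 | 5,7-dihydroxy-6-(3-methylbut-2-en-1-yl)-4H-chromen-4-one | O=c1ccoc2cc(O)c(CC=C(C)C)c(O)c12 | intermediate
15 | 3-methylbut-2-enal (prenal) | CC(C)=CC=O | starting material
16 | 5-hydroxy-8,8-dimethyl-6-(3-methylbut-2-en-1-yl)-4H,8H-pyrano[2,3-h]chromen-4-one | O=c1ccoc2c1c(O)c(CC=C(C)C)c1c2C=CC(C)(C)O1 | intermediate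
17 | 8,8-dimethyl-6-(3-methylbut-2-en-1-yl)-4-oxo-4H,8H-pyrano[2,3-h]chromen-5-yl acetate | O=c1ccoc2c1c(OC(C)=O)c(CC=C(C)C)c1c2C=CC(C)(C)O1 | intermediate
18 | hydroquinone | Oc1ccc(O)cc1 | starting material
19 | 1,4-dimethoxybenzene | COc1ccc(OC)cc1 | intermediate
20 | (2,5-dimethoxyphenyl)lithium | [Li]c1cc(OC)ccc1OC | intermediate
21 | dimethyl (2,5-dimethoxyphenyl)boronate | COB(OC)c1cc(OC)ccc1OC | intermediate
22 | 2,5-dimethoxyphenol | COc1ccc(OC)c(O)c1 | intermediate
23 | 3-chloro-3-methylbut-1-yne | CC(C)(Cl)C#C | starting material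
24 | 1,4-dimethoxy-2-[(2-methylbut-3-yn-2-yl)oxy]benzene | COc1ccc(OC)c(OC(C)(C)C#C)c1 | intermediate
25 | 5,8-dimethoxy-2,2-dimethyl-2H-chromene | COc1ccc(OC)c2c1C=CC(C)(C)O2 | intermediate
26 | 2,2-dimethyl-2H-chromene-5,8-dione | O=C1C=CC(=O)C2=C1C=CC(C)(C)O2 | intermediate
27 | 3-(2,2-dimethyl-5,8-dioxo-5,8-dihydro-2H-chromen-6-yl)-8,8-dimethyl-6-(3-methylbut-2-en-1-yl)-4-oxo-4H,8H-pyrano[2,3-h]chromen-5-yl acetate | O=c1c(C3=CC(=O)C4=C(C=CC(C)(C)O4)C3=O)coc2c1c(OC(C)=O)c(CC=C(C)C)c1c2C=CC(C)(C)O1 | intermediate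
28 | 5-O-acetyl derivative of the target (coumaronochromone with 5-OAc and free 5′-OH) | CC(C)=CCc1c2c(c3oc4oc5c6c(c(O)cc5c4c(=O)c3c1OC(C)=O)OC(C)(C)C=C6)C=CC(C)(C)O2 | intermediate
29 | CNP0323631.0: benzofuro[2,3-b]chromen-4-one with 5-OH, 6-prenyl, a 2,2-dimethylpyran fused at O7/C8, 5′-OH and a 2,2-dimethylpyran fused at O4′/C3′ (achiral) | CC(C)=CCc1c2c(c3oc4oc5c6c(c(O)cc5c4c(=O)c3c1O)OC(C)(C)C=C6)C=CC(C)(C)O2 | target

## Step count and risks

Total steps: 14 (steps 1–7 ring A/C fragment, steps 8–12 ring B fragment, steps 13–14 union and furan closure).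
Longest linear sequence: 9 (steps 1–7, 13, 14).

**Step 13 (dehydrogenative coupling).** Risks are Pd(II) attack on the prenyl or chromene alkenes, quinone homocoupling, and the wrong quinone regiochemistry. The fallback makes the same bond by a Suzuki–Miyaura coupling; it sets out from 12 and 25 and comes back at 27. Enaminone 12 is isolated instead of being cyclised and treated with I2/pyridine in CHCl3 to give 3-iodo-5,7-bis(methoxymethoxy)-6-(3-methylbut-2-en-1-yl)-4H-chromen-4-one F1. HCl/MeOH gives 5,7-dihydroxy-3-iodo-6-(3-methylbut-2-en-1-yl)-4H-chromen-4-one F2, and prenal in pyridine gives 5-hydroxy-3-iodo-8,8-dimethyl-6-(3-methylbut-2-en-1-yl)-4H,8H-pyrano[2,3-h]chromen-4-one F3. Chromene 25 is brominated para to the ring oxygen (NBS, MeCN, 0 °C) to 6-bromo-5,8-dimethoxy-2,2-dimethyl-2H-chromene F4 and borylated (B2pin2, Pd(dppf)Cl2, KOAc, dioxane, 80 °C) to 2-(5,8-dimethoxy-2,2-dimethyl-2H-chromen-6-yl)-4,4,5,5-tetramethyl-1,3,2-dioxaborolane F5. Coupling of F3 with F5 (Pd(dppf)Cl2, K2CO3, dioxane/H2O, 80 °C) gives 3-(5,8-dimethoxy-2,2-dimethyl-2H-chromen-6-yl)-5-hydroxy-8,8-dimethyl-6-(3-methylbut-2-en-1-yl)-4H,8H-pyrano[2,3-h]chromen-4-one F6. Acetylation (Ac2O, DMAP, pyridine) gives 3-(5,8-dimethoxy-2,2-dimethyl-2H-chromen-6-yl)-8,8-dimethyl-6-(3-methylbut-2-en-1-yl)-4-oxo-4H,8H-pyrano[2,3-h]chromen-5-yl acetate F7, and CAN in MeCN/H2O at 0 °C oxidises the dimethoxyarene to quinone 27.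

**Step 14 (proposed new cycloisomerisation).** It is untested; the quinone may decompose, the alkenes may react with the Lewis acid, or the zwitterion may not form. The fallback uses the established dehydrogenative cyclisation of 2′-hydroxyisoflavones; it sets out from 27 and comes back at 29. Quinone 27 is reduced (Na2S2O4, EtOAc/H2O) to 3-(5,8-dihydroxy-2,2-dimethyl-2H-chromen-6-yl)-8,8-dimethyl-6-(3-methylbut-2-en-1-yl)-4-oxo-4H,8H-pyrano[2,3-h]chromen-5-yl acetate F8. The less hindered hydroxyl is acetylated (AcCl 1.0 equiv, 2,6-lutidine, CH2Cl2, −40 °C) to 3-(8-acetoxy-5-hydroxy-2,2-dimethyl-2H-chromen-6-yl)-8,8-dimethyl-6-(3-methylbut-2-en-1-yl)-4-oxo-4H,8H-pyrano[2,3-h]chromen-5-yl acetate F9. DDQ in 1,4-dioxane at 80 °C closes the furan ring to the 5,5′-di-O-acetyl derivative of the target F10, and K2CO3/MeOH at 0 °C under argon gives 29.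

**Step 4 (ortho-C-acetylation).** Risks are O-acylation instead of C-acylation and MOM loss at the Lewis-acidic magnesium. The fallback replaces direct acylation by halogenation and halogen–metal exchange; it sets out from 7 and comes back at 10. Phenol 7 is brominated (NBS, CH2Cl2, −78 °C) to 2-bromo-3,5-bis(methoxymethoxy)-4-(3-methylbut-2-en-1-yl)phenol F11. Treatment with n-BuLi (2.1 equiv, THF, −78 °C; O–H deprotonation then Br/Li exchange, faster than benzylic deprotonation at this temperature) and N-methoxy-N-methylacetamide gives 10.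

## Further compounds

F1 | step 13 | 3-iodo-5,7-bis(methoxymethoxy)-6-(3-methylbut-2-en-1-yl)-4H-chromen-4-one | O=c1c(I)coc2cc(OCOC)c(CC=C(C)C)c(OCOC)c12
F2 | step 13 | 5,7-dihydroxy-3-iodo-6-(3-methylbut-2-en-1-yl)-4H-chromen-4-one | O=c1c(I)coc2cc(O)c(CC=C(C)C)c(O)c12
F3 | step 13 | 5-hydroxy-3-iodo-8,8-dimethyl-6-(3-methylbut-2-en-1-yl)-4H,8H-pyrano[2,3-h]chromen-4-one | O=c1c(I)coc2c1c(O)c(CC=C(C)C)c1c2C=CC(C)(C)O1
F4 | step 13 | 6-bromo-5,8-dimethoxy-2,2-dimethyl-2H-chromene | COc1c(Br)cc(OC)c2OC(C)(C)C=Cc12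
F5 | step 13 | 2-(5,8-dimethoxy-2,2-dimethyl-2H-chromen-6-yl)-4,4,5,5-tetramethyl-1,3,2-dioxaborolane | COc1c(B3OC(C)(C)C(C)(C)O3)cc(OC)c2OC(C)(C)C=Cc12
F6 | step 13 | 3-(5,8-dimethoxy-2,2-dimethyl-2H-chromen-6-yl)-5-hydroxy-8,8-dimethyl-6-(3-methylbut-2-en-1-yl)-4H,8H-pyrano[2,3-h]chromen-4-one | O=c1c(-c3cc(OC)c4OC(C)(C)C=Cc4c3OC)coc2c1c(O)c(CC=C(C)C)c1c2C=CC(C)(C)O1
F7 | step 13 | 3-(5,8-dimethoxy-2,2-dimethyl-2H-chromen-6-yl)-8,8-dimethyl-6-(3-methylbut-2-en-1-yl)-4-oxo-4H,8H-pyrano[2,3-h]chromen-5-yl acetate | O=c1c(-c3cc(OC)c4OC(C)(C)C=Cc4c3OC)coc2c1c(OC(C)=O)c(CC=C(C)C)c1c2C=CC(C)(C)O1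
F8 | step 14 | 3-(5,8-dihydroxy-2,2-dimethyl-2H-chromen-6-yl)-8,8-dimethyl-6-(3-methylbut-2-en-1-yl)-4-oxo-4H,8H-pyrano[2,3-h]chromen-5-yl acetate | O=c1c(-c3cc(O)c4OC(C)(C)C=Cc4c3O)coc2c1c(OC(C)=O)c(CC=C(C)C)c1c2C=CC(C)(C)O1
F9 | step 14 | 3-(8-acetoxy-5-hydroxy-2,2-dimethyl-2H-chromen-6-yl)-8,8-dimethyl-6-(3-methylbut-2-en-1-yl)-4-oxo-4H,8H-pyrano[2,3-h]chromen-5-yl acetate | O=c1c(-c3cc(OC(C)=O)c4OC(C)(C)C=Cc4c3O)coc2c1c(OC(C)=O)c(CC=C(C)C)c1c2C=CC(C)(C)O1
F10 | step 14 | 5,5′-di-O-acetyl derivative of the target | CC(C)=CCc1c2c(c3oc4oc5c6c(c(OC(C)=O)cc5c4c(=O)c3c1OC(C)=O)OC(C)(C)C=C6)C=CC(C)(C)O2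
F11 | step 4 | 2-bromo-3,5-bis(methoxymethoxy)-4-(3-methylbut-2-en-1-yl)phenol | COCOc1cc(O)c(Br)c(OCOC)c1CC=C(C)C
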